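**Plan**
- Cuts: the isopropyl ether on O5 of coumarin B; the lactone ring of B at C4–C4a and O1–C2 (phenol + ethyl propiolate); the lactone ring of A at C3=C4 and O1–C2 (salicylaldehyde + ester ylide); the benzene ring of A at C5–C6 and C7–C8 (2-pyranone + 1,1-dimethoxyethene); the diaryl ether O–C8 bond (pyranone carbenoid + phenol).
- Enabling feature: in the benzene ring of coumarin A, C4a bears carbon C4 para to the methoxy carbon C7, with the oxygenated carbons C8a and C8 between them. A 5-carbomethoxy-2-pyranone supplies this (ester → C4, O on C4 → O1, aryloxy on C3 → C8) and the acetal carbon of a ketene acetal supplies C7–OMe, after loss of CO2 and methanol.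
- Forward order: 2-pyranone ring, diaryl ether by O–H insertion, benzene ring of A (key cycloaddition), lactone of A (Wittig), lactone of B (Pd hydroarylation), dealkylation. The C2-symmetric resorcinol ring of B and the isopropyl block on its para oxygen fix the direction of the last annulation.
- Stereochemistry: the target has no stereocentre, so nothing has to be set.

Key step: step 8

Remark: the hindered diaryl ether is assumed to rotate freely, so the target is one achiral compound and no enantioselective step is needed; 2,4,6-trihydroxybenzaldehyde (formylphloroglucinol) is taken as a purchasable starting material.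

**Step 1**
Reactants: 1 2,4,6-trihydroxybenzaldehyde
Product: 2 2,6-dihydroxy-4-(propan-2-yloxy)benzaldehyde
Conditions: 2-bromopropane (1.2 equiv), CsHCO3 (1.5 equiv), MeCN, 70 °C, sealed vessel
Reagents that add atoms: 2-bromopropane, CC(C)Br
Why: Bicarbonate-mediated Williamson alkylation should go at O4, the most acidic hydroxyl and the only one not chelated to the formyl group, as in the selective 4-O-alkylation of 2,4-dihydroxyaryl carbonyl compounds.

**Step 2**
Reactants: 2 2,6-dihydroxy-4-(propan-2-yloxy)benzaldehyde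
Product: 3 2,6-bis(methoxymethoxy)-4-(propan-2-yloxy)benzaldehyde
Conditions: NaH (2.5 equiv), MOMCl (2.5 equiv), DMF, 0 °C → rt
Reagents that add atoms: chloromethyl methyl ether, COCCl
Why: Full deprotonation with NaH overcomes the hydrogen bonding of the ortho hydroxyls, so Williamson alkylation with MOMCl should protect both, and the aldehyde has no α-hydrogen to interfere.

**Step 3**
Reactants: 3 2,6-bis(methoxymethoxy)-4-(propan-2-yloxy)benzaldehyde
Product: 5 2,6-bis(methoxymethoxy)-4-(propan-2-yloxy)phenol, via aryl formate 4 (not isolated)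
Conditions: mCPBA, CH2Cl2, 0 °C → rt; then K2CO3 (cat.), MeOH, rt
Reagents that add atoms: 3-chloroperoxybenzoic acid, O=C(OO)c1cccc(Cl)c1
Why: In this Baeyer–Villiger (Dakin-type) oxidation the electron-rich trialkoxyaryl group migrates in preference to hydrogen, and methanolysis of the formate then frees the phenol while the MOM and isopropyl ethers are inert to peracid and carbonate.

**Step 4**
Reactants: 6 dimethyl 3-oxopentanedioate
Product: 8 methyl 4-hydroxy-2-oxo-2H-pyran-5-carboxylate, via methoxymethylidene diester 7 (not isolated)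
Conditions: HC(OMe)3 (1.1 equiv), Ac2O, 130 °C; concentrate; then 2 M aq. HCl, rt
Reagents that add atoms: trimethyl orthoformate, COC(OC)OC; water, O
Why: Orthoformate/acetic anhydride alkoxymethylenation of one active methylene, then acid hydrolysis of the enol ether and lactonisation of the hydroxymethylene group onto the remote ester, should give the 4-hydroxy-2-pyranone while no sensitive group is yet present.

**Step 5**
Reactants: 8 methyl 4-hydroxy-2-oxo-2H-pyran-5-carboxylate
Product: 9 methyl 3-diazo-2,4-dioxo-3,4-dihydro-2H-pyran-5-carboxylate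
Conditions: p-ABSA, Et3N, MeCN, 0 °C → rt; non-aqueous work-up
Reagents that add atoms: 4-acetamidobenzenesulfonyl azide, CC(=O)Nc1ccc(cc1)S(=O)(=O)N=[N+]=[N-]
Why: Regitz diazo transfer to C3, the nucleophilic carbon of the cyclic 1,3-dicarbonyl, is the reaction known for 4-hydroxycoumarin and 4-hydroxy-6-methyl-2-pyranone.

**Step 6**
Reactants: 9 methyl 3-diazo-2,4-dioxo-3,4-dihydro-2H-pyran-5-carboxylate; 5 2,6-bis(methoxymethoxy)-4-(propan-2-yloxy)phenol
Product: 10 methyl 3-[2,6-bis(methoxymethoxy)-4-(propan-2-yloxy)phenoxy]-4-hydroxy-2-oxo-2H-pyran-5-carboxylate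
Conditions: Rh2(OAc)4 (1 mol %), 1,2-dichloroethane, 60 °C, slow addition of 9 to 5
Reagents that add atoms: none
Why: Rhodium-carbenoid O–H insertion of a cyclic 2-diazo-1,3-dicarbonyl into a phenol (oxonium ylide, then proton shift) forms the hindered aryl–O–C3 bond without an SN2 step, and the adduct should tautomerise to the 4-hydroxy-2-pyranone.

**Step 7**
Reactants: 10 methyl 3-[2,6-bis(methoxymethoxy)-4-(propan-2-yloxy)phenoxy]-4-hydroxy-2-oxo-2H-pyran-5-carboxylate
Product: 11 methyl 3-[2,6-bis(methoxymethoxy)-4-(propan-2-yloxy)phenoxy]-4-(methoxymethoxy)-2-oxo-2H-pyran-5-carboxylate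
Conditions: MOMCl, iPr2NEt, CH2Cl2, 0 °C
Reagents that add atoms: chloromethyl methyl ether, COCCl
Why: O-alkylation of the vinylogous acid with a hard electrophile and a hindered amine base should give the 4-alkoxy-2-pyranone, which removes the acidic proton that would destroy the ketene acetal in the next step.

**Step 8**
Reactants: 11 methyl 3-[2,6-bis(methoxymethoxy)-4-(propan-2-yloxy)phenoxy]-4-(methoxymethoxy)-2-oxo-2H-pyran-5-carboxylate; 12 1,1-dimethoxyethene
Product: 15 methyl 3-[2,6-bis(methoxymethoxy)-4-(propan-2-yloxy)phenoxy]-4-methoxy-2-(methoxymethoxy)benzoate, via bridged lactone cycloadduct 13 (not isolated), via dimethoxycyclohexadiene 14 (not isolated)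
Conditions: 12 (excess), toluene, 110 °C, sealed base-washed tube
Reagents that add atoms: none
Why: In an inverse-electron-demand Diels–Alder reaction the ester-activated 2-pyranone 11 reacts as the electron-poor diene across C3–C6 with the electron-rich ketene acetal 12 to give bridged lactone 13, which loses CO2 by retro-[4+2] to cyclohexadiene 14 and then methanol by 1,2-elimination to arene 15. The closest known reaction is the conversion of methyl coumalate and other 5-carboalkoxy-2-pyranones into 4-alkoxybenzoates with ketene acetals. The carbocycle closes by intermolecular [4+2] cycloaddition, the pyranone C6–CH2 and C3–C(OMe)2 bonds forming in one asynchronous event from four pyranone carbons and the two alkene carbons. No stereocentre survives, since the two bridgehead centres of racemic 13 are destroyed when CO2 leaves. The step needs one regiochemistry, the nucleophilic CH2 of 12 bonding to C6, and this is secured because C6 is the unsubstituted terminus β to the ester and vinylogous to the lactone carbonyl, so the acetal carbon ends next to the aryloxy carbon and para to the ester. Aromatisation is unambiguous because only the CH2–C(OMe)2 pair of 14 has a hydrogen next to a leaving group.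

**Step 9**
Reactants: 15 methyl 3-[2,6-bis(methoxymethoxy)-4-(propan-2-yloxy)phenoxy]-4-methoxy-2-(methoxymethoxy)benzoate
Product: 16 {3-[2,6-bis(methoxymethoxy)-4-(propan-2-yloxy)phenoxy]-4-methoxy-2-(methoxymethoxy)phenyl}methanol
Conditions: LiAlH4, THF, 0 °C
Reagents that add atoms: none
Why: Hydride reduction of the benzoate to the benzylic alcohol leaves aryl ethers and MOM acetals untouched and avoids the over-reduction problem of a direct ester-to-aldehyde reduction.

**Step 10**
Reactants: 16 {3-[2,6-bis(methoxymethoxy)-4-(propan-2-yloxy)phenoxy]-4-methoxy-2-(methoxymethoxy)phenyl}methanol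
Product: 17 3-[2,6-bis(methoxymethoxy)-4-(propan-2-yloxy)phenoxy]-4-methoxy-2-(methoxymethoxy)benzaldehyde
Conditions: activated MnO2, CH2Cl2, rt
Reagents that add atoms: none
Why: Manganese dioxide oxidises benzylic alcohols selectively to aldehydes under neutral conditions that the fully protected, electron-rich rings should tolerate.

**Step 11**
Reactants: 17 3-[2,6-bis(methoxymethoxy)-4-(propan-2-yloxy)phenoxy]-4-methoxy-2-(methoxymethoxy)benzaldehyde
Product: 18 3-[2,6-dihydroxy-4-(propan-2-yloxy)phenoxy]-2-hydroxy-4-methoxybenzaldehyde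
Conditions: conc. HCl (cat.), MeOH, 50 °C
Reagents that add atoms: none
Why: Acid-catalysed transacetalisation to methanol removes all three aryl MOM groups at once, whereas the isopropyl, methyl and diaryl ethers are stable to dilute acid.

**Step 12**
Reactants: 18 3-[2,6-dihydroxy-4-(propan-2-yloxy)phenoxy]-2-hydroxy-4-methoxybenzaldehyde
Product: 21 8-[2,6-dihydroxy-4-(propan-2-yloxy)phenoxy]-7-methoxy-2H-chromen-2-one, via E-cinnamate 19 (not isolated), via Z-cinnamate 20 (not isolated)
Conditions: Ph3P=CHCO2Et (1.5 equiv), PhNEt2, 215 °C (reflux)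
Reagents that add atoms: ethyl (triphenylphosphoranylidene)acetate, CCOC(=O)C=P(c1ccccc1)(c1ccccc1)c1ccccc1
Why: Wittig olefination of the salicylaldehyde in hot diethylaniline is the classical coumarin synthesis, in which thermal E/Z isomerisation of the cinnamate lets the ortho hydroxyl close the lactone with loss of ethanol.

**Step 13**
Reactants: 21 8-[2,6-dihydroxy-4-(propan-2-yloxy)phenoxy]-7-methoxy-2H-chromen-2-one; 22 ethyl propiolate
Product: 24 7-hydroxy-8-[(7-methoxy-2-oxo-2H-chromen-8-yl)oxy]-5-(propan-2-yloxy)-2H-chromen-2-one, via Z-aryl acrylate 23 (not isolated)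
Conditions: 22 (1.1 equiv), Pd(OAc)2 (5 mol %), NaOAc (cat.), HCO2H, rt
Reagents that add atoms: none
Why: Palladium-catalysed hydroarylation of an alkynoate by an electron-rich phenol followed by lactonisation is a known coumarin synthesis; here the two ortho C–H positions are equivalent by symmetry and the isopropyl ether on the para oxygen leaves only the hydroxyl next to the diaryl ether able to lactonise.

**Step 14**
Reactants: 24 7-hydroxy-8-[(7-methoxy-2-oxo-2H-chromen-8-yl)oxy]-5-(propan-2-yloxy)-2H-chromen-2-one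
Product: 25 5,7-dihydroxy-8-[(7-methoxy-2-oxo-2H-chromen-8-yl)oxy]-2H-chromen-2-one (CNP0305396.0)
Conditions: BCl3 (excess), CH2Cl2, −78 → 0 °C; aqueous work-up
Reagents that add atoms: none
Why: Boron trichloride cleaves aryl isopropyl ethers through the secondary cation much faster than aryl methyl ethers that are not ortho to a carbonyl, so the 7-methoxy group, both lactones and the diaryl ether should survive.

**Compound list**
1 | 2,4,6-trihydroxybenzaldehyde | O=Cc1c(O)cc(O)cc1O | starting material
2 | 2,6-dihydroxy-4-(propan-2-yloxy)benzaldehyde | CC(C)Oc1cc(O)c(C=O)c(O)c1 | intermediate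
3 | 2,6-bis(methoxymethoxy)-4-(propan-2-yloxy)benzaldehyde | COCOc1cc(OC(C)C)cc(OCOC)c1C=O | intermediate
4 | 2,6-bis(methoxymethoxy)-4-(propan-2-yloxy)phenyl formate | COCOc1cc(OC(C)C)cc(OCOC)c1OC=O | intermediate (not isolated)
5 | 2,6-bis(methoxymethoxy)-4-(propan-2-yloxy)phenol | COCOc1cc(OC(C)C)cc(OCOC)c1O | intermediate
6 | dimethyl 3-oxopentanedioate | COC(=O)CC(=O)CC(=O)OC | starting material
7 | dimethyl 2-(methoxymethylidene)-3-oxopentanedioate (E/Z mixture) | COC=C(C(=O)OC)C(=O)CC(=O)OC | intermediate (not isolated)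
8 | methyl 4-hydroxy-2-oxo-2H-pyran-5-carboxylate | COC(=O)c1coc(=O)cc1O | intermediate
9 | methyl 3-diazo-2,4-dioxo-3,4-dihydro-2H-pyran-5-carboxylate | COC(=O)C1=COC(=O)C(=[N+]=[N-])C1=O | intermediate
10 | methyl 3-[2,6-bis(methoxymethoxy)-4-(propan-2-yloxy)phenoxy]-4-hydroxy-2-oxo-2H-pyran-5-carboxylate | COC(=O)c1coc(=O)c(Oc2c(OCOC)cc(OC(C)C)cc2OCOC)c1O | intermediate
11 | methyl 3-[2,6-bis(methoxymethoxy)-4-(propan-2-yloxy)phenoxy]-4-(methoxymethoxy)-2-oxo-2H-pyran-5-carboxylate | COCOc1c(Oc2c(OCOC)cc(OC(C)C)cc2OCOC)c(=O)occ1C(=O)OC | intermediate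
12 | 1,1-dimethoxyethene | C=C(OC)OC | starting material
13 | methyl 4-[2,6-bis(methoxymethoxy)-4-(propan-2-yloxy)phenoxy]-8,8-dimethoxy-5-(methoxymethoxy)-3-oxo-2-oxabicyclo[2.2.2]oct-5-ene-6-carboxylate (racemic) | COC(=O)C1=C(OCOC)C2(Oc3c(OCOC)cc(OC(C)C)cc3OCOC)C(=O)OC1CC2(OC)OC | intermediate (not isolated)
14 | methyl 5-[2,6-bis(methoxymethoxy)-4-(propan-2-yloxy)phenoxy]-4,4-dimethoxy-6-(methoxymethoxy)cyclohexa-1,5-diene-1-carboxylate | COC(=O)C1=CCC(OC)(OC)C(Oc2c(OCOC)cc(OC(C)C)cc2OCOC)=C1OCOC | intermediate (not isolated)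
15 | methyl 3-[2,6-bis(methoxymethoxy)-4-(propan-2-yloxy)phenoxy]-4-methoxy-2-(methoxymethoxy)benzoate | COC(=O)c1ccc(OC)c(Oc2c(OCOC)cc(OC(C)C)cc2OCOC)c1OCOC | intermediate
16 | {3-[2,6-bis(methoxymethoxy)-4-(propan-2-yloxy)phenoxy]-4-methoxy-2-(methoxymethoxy)phenyl}methanol | COCOc1c(CO)ccc(OC)c1Oc1c(OCOC)cc(OC(C)C)cc1OCOC | intermediate
17 | 3-[2,6-bis(methoxymethoxy)-4-(propan-2-yloxy)phenoxy]-4-methoxy-2-(methoxymethoxy)benzaldehyde | COCOc1c(C=O)ccc(OC)c1Oc1c(OCOC)cc(OC(C)C)cc1OCOC | intermediate
18 | 3-[2,6-dihydroxy-4-(propan-2-yloxy)phenoxy]-2-hydroxy-4-methoxybenzaldehyde | COc1ccc(C=O)c(O)c1Oc1c(O)cc(OC(C)C)cc1O | intermediate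
19 | ethyl (2E)-3-{3-[2,6-dihydroxy-4-(propan-2-yloxy)phenoxy]-2-hydroxy-4-methoxyphenyl}prop-2-enoate | CCOC(=O)/C=C/c1ccc(OC)c(Oc2c(O)cc(OC(C)C)cc2O)c1O | intermediate (not isolated)
20 | ethyl (2Z)-3-{3-[2,6-dihydroxy-4-(propan-2-yloxy)phenoxy]-2-hydroxy-4-methoxyphenyl}prop-2-enoate | CCOC(=O)/C=C\c1ccc(OC)c(Oc2c(O)cc(OC(C)C)cc2O)c1O | intermediate (not isolated)
21 | 8-[2,6-dihydroxy-4-(propan-2-yloxy)phenoxy]-7-methoxy-2H-chromen-2-one | COc1ccc2ccc(=O)oc2c1Oc1c(O)cc(OC(C)C)cc1O | intermediate
22 | ethyl propiolate | C#CC(=O)OCC | starting material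
23 | ethyl (2Z)-3-{2,4-dihydroxy-3-[(7-methoxy-2-oxo-2H-chromen-8-yl)oxy]-6-(propan-2-yloxy)phenyl}prop-2-enoate | CCOC(=O)/C=C\c1c(OC(C)C)cc(O)c(Oc2c(OC)ccc3ccc(=O)oc23)c1O | intermediate (not isolated)
24 | 7-hydroxy-8-[(7-methoxy-2-oxo-2H-chromen-8-yl)oxy]-5-(propan-2-yloxy)-2H-chromen-2-one | COc1ccc2ccc(=O)oc2c1Oc1c(O)cc(OC(C)C)c2ccc(=O)oc12 | intermediate
25 | 5,7-dihydroxy-8-[(7-methoxy-2-oxo-2H-chromen-8-yl)oxy]-2H-chromen-2-one | COc1ccc2ccc(=O)oc2c1Oc1c(O)cc(O)c2ccc(=O)oc12 | target

**Step count and risks**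
Total: 14 steps. Longest linear sequence: 12 steps (steps 1–3, then 6–14); the pyranone branch (steps 4–5) joins at step 6.

Steps most likely to fail:

1. Step 8. The aryloxy and MOM-oxy donors on C3 and C4 may slow the cycloaddition enough that thermal oligomerisation of the ketene acetal, or its addition–elimination at C4 with loss of the MOM-oxy group, overtakes the [4+2] path. The fallback makes the diaryl ether by aryl transfer from iodine(III) instead of building ring A; it sets out from phenol 5 and comes back at coumarin 21. Commercial 7-hydroxycoumarin would be iodinated at C8 (I2, KI, aq. NH3) to 7-hydroxy-8-iodo-2H-chromen-2-one F1 and methylated (MeI, K2CO3, acetone) to 8-iodo-7-methoxy-2H-chromen-2-one F2. One-pot oxidation and arene ligation (mCPBA, TsOH·H2O, MeCN, then 1,3,5-trimethoxybenzene) should give (7-methoxy-2-oxo-2H-chromen-8-yl)(2,4,6-trimethoxyphenyl)iodonium tosylate F3. Metal-free O-arylation of 5 with F3 (K2CO3, toluene, 60 °C), a reaction that tolerates ortho substituents on both partners and transfers the aryl group that is not the trimethoxyphenyl auxiliary, would give 8-[2,6-bis(methoxymethoxy)-4-(propan-2-yloxy)phenoxy]-7-methoxy-2H-chromen-2-one F4. HCl in MeOH would then remove the two MOM groups to give 21.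

2. Step 6. The carbenoid may attack a ring carbon of the very electron-rich phenol instead of its hindered oxygen, and the diazo pyrandione may be opened by nucleophiles at its electrophilic C6 before it reaches the catalyst. The fallback forms the ether by substitution at an sp3 carbon and builds the pyranone afterwards; it sets out from 6 and 5 and comes back at 10. Chlorination of 6 (SO2Cl2, CH2Cl2, 0 °C) would give dimethyl 2-chloro-3-oxopentanedioate F5. Displacement of chloride by the phenoxide of 5 (K2CO3, acetone) would give dimethyl 2-[2,6-bis(methoxymethoxy)-4-(propan-2-yloxy)phenoxy]-3-oxopentanedioate F6. Condensation at the remaining methylene with DMF dimethyl acetal (toluene, rt) would give dimethyl 2-[2,6-bis(methoxymethoxy)-4-(propan-2-yloxy)phenoxy]-4-[(dimethylamino)methylidene]-3-oxopentanedioate F7. Hydrolysis of the enaminone and lactonisation in aqueous acetic acid, mild enough for the MOM ethers, would give 10.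

3. Step 13. A second hydroarylation at the remaining activated C–H of ring B, or stalling of the catalyst as palladium black in formic acid, may erode the annulation. The fallback builds the lactone of B by formylation and olefination; it sets out from 21 and comes back at 24. Magnesium-mediated ortho-formylation (MgCl2, Et3N, paraformaldehyde, MeCN, reflux) would give 2,4-dihydroxy-3-[(7-methoxy-2-oxo-2H-chromen-8-yl)oxy]-6-(propan-2-yloxy)benzaldehyde F8. Wittig reaction with Ph3P=CHCO2Et in diethylaniline at 215 °C would give ethyl (2E)-3-{2,4-dihydroxy-3-[(7-methoxy-2-oxo-2H-chromen-8-yl)oxy]-6-(propan-2-yloxy)phenyl}prop-2-enoate F9, not isolated, which isomerises to 23 and lactonises to 24 through the only hydroxyl next to the side chain.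

**Further compounds**
F1 | step 8 | 7-hydroxy-8-iodo-2H-chromen-2-one | Oc1ccc2ccc(=O)oc2c1I
F2 | step 8 | 8-iodo-7-methoxy-2H-chromen-2-one | COc1ccc2ccc(=O)oc2c1I
F3 | step 8 | (7-methoxy-2-oxo-2H-chromen-8-yl)(2,4,6-trimethoxyphenyl)iodonium tosylate | COc1cc(OC)c([I+]c2c(OC)ccc3ccc(=O)oc23)c(OC)c1.Cc1ccc(cc1)S(=O)(=O)[O-]
F4 | step 8 | 8-[2,6-bis(methoxymethoxy)-4-(propan-2-yloxy)phenoxy]-7-methoxy-2H-chromen-2-one | COCOc1cc(OC(C)C)cc(OCOC)c1Oc1c(OC)ccc2ccc(=O)oc12
F5 | step 6 | dimethyl 2-chloro-3-oxopentanedioate (racemic) | COC(=O)CC(=O)C(Cl)C(=O)OC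
F6 | step 6 | dimethyl 2-[2,6-bis(methoxymethoxy)-4-(propan-2-yloxy)phenoxy]-3-oxopentanedioate (racemic) | COC(=O)CC(=O)C(Oc1c(OCOC)cc(OC(C)C)cc1OCOC)C(=O)OC
F7 | step 6 | dimethyl 2-[2,6-bis(methoxymethoxy)-4-(propan-2-yloxy)phenoxy]-4-[(dimethylamino)methylidene]-3-oxopentanedioate (racemic) | COC(=O)C(=CN(C)C)C(=O)C(Oc1c(OCOC)cc(OC(C)C)cc1OCOC)C(=O)OC
F8 | step 13 | 2,4-dihydroxy-3-[(7-methoxy-2-oxo-2H-chromen-8-yl)oxy]-6-(propan-2-yloxy)benzaldehyde | O=Cc1c(OC(C)C)cc(O)c(Oc2c(OC)ccc3ccc(=O)oc23)c1O
F9 | step 13 | ethyl (2E)-3-{2,4-dihydroxy-3-[(7-methoxy-2-oxo-2H-chromen-8-yl)oxy]-6-(propan-2-yloxy)phenyl}prop-2-enoate | CCOC(=O)/C=C/c1c(OC(C)C)cc(O)c(Oc2c(OC)ccc3ccc(=O)oc23)c1O
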